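**Retrosynthetic overview**

- The target is a (2R,3R,4S)-chroman: ring A (benzo ring C4a–C8a with 5,7-OH and 6-CHO), ring C (pyran ring O1, C2, C3, C4) and ring B (3,5-diformyl-2,4,6-trihydroxyphenyl on C2).
- Feature used: the vicinal stereocentres C3 (isopropyl) and C4 (isobutyl, bonded to C4a of ring A) are the two alkene carbons of a (Z)-4-methylpent-1-enylboron ate complex whose boron stands where C2 will be. One conjunctive coupling forms C3–CH(CH3)2 and C4–C4a.
- Boron is then exchanged for C2 (CH2 insertion, oxidation to the aldehyde), and ring B is added to C2 as an aryllithium.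
- Ring order: rings A and B are bought as arenes. Ring C is the only ring formed, by acid closure of O1–C2, followed by debenzylation, twofold formylation of ring B and demethylation of ring A.

Key step: step 6

**Assumptions (remarks on the chemistry)**

- Boron carries the mac diol (cis-1,2-dimethylacenaphthene-1,2-diol) rather than pinacol, because ate complexes of β-substituted alkenyl pinacol boronates tend to transfer the alkenyl group directly to palladium, and the mac ester is the known remedy.
- The ligand antipode that delivers 13 in a test coupling is used.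

**Route**

Step 1
Reactants: 1 acenaphthoquinone
Product: 2 cis-1,2-dimethyl-1,2-dihydroacenaphthylene-1,2-diol (mac diol, meso)
Conditions: AlMe3 (3 equiv), toluene, 0 °C → rt; aq. HCl; recrystallisation
Reagents that add atoms: trimethylaluminium C[Al](C)C
Why: Twofold 1,2-addition of methyl to the 1,2-diketone, in which the aluminium alkoxide formed first shields its own face so that the second methyl should enter anti to it and give mainly the cis diol, freed of trans isomer by crystallisation.

Step 2
Reactants: 3 4-methylpent-1-yne; 4 catecholborane; 2 mac diol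
Product: 6 (Z)-4-methylpent-1-enylboronic acid mac ester, via catechol alkenylboronate 5 (not isolated)
Conditions: [Rh(cod)Cl]2 (1.5 mol %), P(i-Pr)3 (6 mol %), Et3N, cyclohexane, rt, alkyne in excess; then 2, rt
Reagents that add atoms: none
Why: Rhodium-catalysed trans-hydroboration of the terminal alkyne through a rhodium vinylidene places boron on C1 cis to the alkyl chain (Z-alkenylboronate), and the labile catechol ester is then exchanged for the more stable dialkoxy ester by transesterification.

Step 3
Reactants: 7 4-hydroxy-2,6-dimethoxybenzaldehyde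
Product: 8 3-bromo-4-hydroxy-2,6-dimethoxybenzaldehyde
Conditions: NBS (1.0 equiv), MeCN, 0 °C
Reagents that add atoms: N-bromosuccinimide O=C1CCC(=O)N1Br
Why: Electrophilic aromatic bromination ortho to the free phenol, where the two open positions are equivalent, so one equivalent of NBS should give a single monobromide.

Step 4
Reactants: 8 3-bromo-4-hydroxy-2,6-dimethoxybenzaldehyde
Product: 9 3-bromo-2,6-dimethoxy-4-(methoxymethoxy)benzaldehyde
Conditions: MOMCl, i-Pr2NEt, CH2Cl2, 0 °C → rt
Reagents that add atoms: chloromethyl methyl ether COCCl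
Why: O-alkylation of the acidic phenol (Williamson-type ether synthesis) installs the small MOM group, which keeps the position ortho to bromine as open as possible and later leaves during ring closure.

Step 5
Reactants: 9 3-bromo-2,6-dimethoxy-4-(methoxymethoxy)benzaldehyde
Product: 10 2-[3-bromo-2,6-dimethoxy-4-(methoxymethoxy)phenyl]-1,3-dioxolane (ring A bromide)
Conditions: Me3SiOCH2CH2OSiMe3, Me3SiOTf (5 mol %), CH2Cl2, −78 → −20 °C; pyridine quench
Reagents that add atoms: 1,2-bis(trimethylsilyloxy)ethane C[Si](C)(C)OCCO[Si](C)(C)C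
Why: Noyori acetalisation under aprotic, catalytic Lewis-acid conditions at low temperature should convert the hindered, electron-rich aldehyde into the dioxolane without cleaving the aryl MOM ether.

Step 6
Reactants: 6 (Z)-4-methylpent-1-enylboronic acid mac ester; 11 isopropyllithium; 10 ring A bromide
Product: 13 mac ester of (3R,4S)-4-[3-(1,3-dioxolan-2-yl)-2,4-dimethoxy-6-(methoxymethoxy)phenyl]-2,6-dimethylheptan-3-ylboronic acid, via lithium alkenyl(isopropyl)borate 12 (not isolated)
Conditions: 11 (1.0 equiv to 6), Et2O, −78 °C → rt; then 10, Pd(OAc)2 (5 mol %), MandyPhos, i.e. 1,1'-bis[bis(4-methoxy-3,5-dimethylphenyl)phosphino]-2,2'-bis[(dimethylamino)(phenyl)methyl]ferrocene (6 mol %, enantiomer giving 13), CF3SO3K (2 equiv), THF, 60 °C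
Reagents that add atoms: none
Why: Proposed new method: oxidative addition of bromide 10 to zerovalent palladium and bromide abstraction by CF3SO3K should give a cationic arylpalladium species (divalent palladium) that binds the alkene of ate complex 12 and triggers a 1,2-metallate shift, isopropyl moving from boron to C3 on the face opposite to palladium while palladium bonds to C4, after which reductive elimination with retention forms C4–C4a. The closest known reaction is the enantio- and diastereoselective conjunctive cross-coupling of β-substituted alkenyl B(mac) ate complexes with aryl electrophiles, which has not been shown with a secondary migrating group or a doubly ortho-substituted aryl bromide. No ring is closed. C3 and C4 are both new stereocentres: their relative configuration follows from stereospecific anti addition across the Z-alkene (the relation that becomes 3,4-cis once boron is replaced by C2 with retention), and their absolute configuration from the alkene face that the chiral ferrocenyl bisphosphine lets palladium bind. The step needs conjunctive coupling to beat direct transfer of the alkenyl or isopropyl group to palladium and β-hydride elimination from the secondary alkylpalladium intermediate; the hindered mac diol on boron disfavours transmetalation and the wide-bite-angle bisphosphine speeds reductive elimination. Only carbon migrates, because both oxygen ligands of boron are tied into the chelate.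

Step 7
Reactants: 13 secondary mac boronic ester
Product: 15 (2R,3S)-3-[3-(1,3-dioxolan-2-yl)-2,4-dimethoxy-6-(methoxymethoxy)phenyl]-5-methyl-2-(propan-2-yl)hexan-1-ol, via homologated boronic ester 14 (not isolated)
Conditions: BrCH2Cl (3 equiv), n-BuLi (2.5 equiv), THF, −78 °C → rt; then NaOH (3 M aq.), H2O2 (30 %), 0 °C → rt
Reagents that add atoms: bromochloromethane ClCBr; hydrogen peroxide OO
Why: Matteson homologation, in which chloromethyllithium adds to boron and the secondary alkyl group shifts to CH2 with retention at C3, followed by alkaline peroxide oxidation of the primary C–B bond to C–OH (diol 2 is recovered).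

Step 8
Reactants: 15 primary alcohol
Product: 16 (2R,3S)-3-[3-(1,3-dioxolan-2-yl)-2,4-dimethoxy-6-(methoxymethoxy)phenyl]-5-methyl-2-(propan-2-yl)hexanal
Conditions: Dess–Martin periodinane, NaHCO3, CH2Cl2, 0 °C → rt; used without delay
Reagents that add atoms: none
Why: Dess–Martin oxidation under buffered, non-basic conditions should give the α-branched aldehyde without epimerising C3 or opening the acetal.

Step 9
Reactants: 17 1,3,5-tris(benzyloxy)benzene
Product: 18 2-bromo-1,3,5-tris(benzyloxy)benzene
Conditions: NBS (1.0 equiv), CH2Cl2, −78 → 0 °C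
Reagents that add atoms: N-bromosuccinimide O=C1CCC(=O)N1Br
Why: Electrophilic aromatic bromination of the symmetric triether at one of three equivalent, doubly activated positions.

Step 10
Reactants: 18 2-bromo-1,3,5-tris(benzyloxy)benzene; 16 aldehyde
Product: 20 (2R,3S)-3-[3-(1,3-dioxolan-2-yl)-2,4-dimethoxy-6-(methoxymethoxy)phenyl]-5-methyl-2-(propan-2-yl)-1-[2,4,6-tris(benzyloxy)phenyl]hexan-1-ol (both C1 epimers), via 2,4,6-tris(benzyloxy)phenyllithium 19 (not isolated)
Conditions: 18 (1.5 equiv), n-BuLi, THF, −78 °C; then 16, −78 → −40 °C; aq. NH4Cl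
Reagents that add atoms: none
Why: Bromine–lithium exchange gives the aryllithium, whose 1,2-addition to the aldehyde at low temperature should outrun enolisation of the shielded tertiary α-position; the new carbinol centre (future C2) needs no control because it is ionised in the next step.

Step 11
Reactants: 20 carbinol (epimer mixture)
Product: 21 (2R,3R,4S)-5,7-dimethoxy-4-(2-methylpropyl)-3-(propan-2-yl)-2-[2,4,6-tris(benzyloxy)phenyl]chromane-6-carbaldehyde
Conditions: HCl (1 M aq.)/THF 1:4, 0 °C → rt, short reaction time
Reagents that add atoms: water O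
Why: Acid ionises the carbinol to a 2,4,6-trialkoxybenzyl cation that is captured by the ring A oxygen in a 6-membered oxa-cyclisation forming O1–C2 (MOM lost as formaldehyde and methanol) while the dioxolane is hydrolysed; the reversible closure should place the aryl group equatorial and trans to the C3 isopropyl group (R at C2), since the cis isomer would suffer a 1,3-diaxial clash with the pseudoaxial C4 isobutyl group.

Step 12
Reactants: 21 tribenzyl chroman
Product: 22 (2R,3R,4S)-5,7-dimethoxy-4-(2-methylpropyl)-3-(propan-2-yl)-2-(2,4,6-trihydroxyphenyl)chromane-6-carbaldehyde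
Conditions: H2 (1 atm), Pd/C (10 wt % Pd on carbon), EtOAc, rt
Reagents that add atoms: none
Why: Catalytic hydrogenolysis of the three aryl benzyl ethers under neutral conditions, which the hindered electron-rich aldehyde and the C2–O1 ether are expected to survive at ambient pressure.

Step 13
Reactants: 22 triphenol
Product: 23 5-[(2R,3R,4S)-6-formyl-5,7-dimethoxy-4-(2-methylpropyl)-3-(propan-2-yl)chroman-2-yl]-2,4,6-trihydroxybenzene-1,3-dicarbaldehyde
Conditions: POCl3 (4 equiv), DMF (6 equiv), MeCN, 0 °C → rt; then H2O, 40 °C
Reagents that add atoms: N,N-dimethylformamide CN(C)C=O; water O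
Why: Vilsmeier–Haack formylation, in which the free phloroglucinol ring B is far more nucleophilic than ring A (methyl ethers, deactivated by its CHO), so both open positions of ring B should be formylated and C8 left alone.

Step 14
Reactants: 23 dimethyl ether
Product: 24 5-[(2R,3R,4S)-6-formyl-5,7-dihydroxy-4-(2-methylpropyl)-3-(propan-2-yl)chroman-2-yl]-2,4,6-trihydroxybenzene-1,3-dicarbaldehyde (target)
Conditions: BBr3 (8 equiv), CH2Cl2, −78 → 0 °C; then H2O
Reagents that add atoms: none
Why: Lewis-acid cleavage of the two aryl methyl ethers, both ortho to the C6 aldehyde and therefore chelation-assisted, should release the hydrogen-bonded 5,7-dihydroxy aldehyde at low temperature, before the C2–O1 bond to the now electron-poor ring B is attacked.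

**Compound list**

1 | acenaphthoquinone (acenaphthylene-1,2-dione) | O=C1C(=O)c2cccc3cccc1c23 | starting material
2 | cis-1,2-dimethyl-1,2-dihydroacenaphthylene-1,2-diol (mac diol, meso) | C[C@]1(O)c2cccc3cccc(c23)[C@@]1(C)O | intermediate
3 | 4-methylpent-1-yne | CC(C)CC#C | starting material
4 | catecholborane (1,3,2-benzodioxaborole) | B1Oc2ccccc2O1 | starting material
5 | 2-[(Z)-4-methylpent-1-enyl]-1,3,2-benzodioxaborole | CC(C)C/C=C\B1Oc2ccccc2O1 | intermediate (not isolated)
6 | (Z)-4-methylpent-1-enylboronic acid mac ester | CC(C)C/C=C\B1O[C@@]2(C)c3cccc4cccc(c34)[C@@]2(C)O1 | intermediate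
7 | 4-hydroxy-2,6-dimethoxybenzaldehyde | O=Cc1c(OC)cc(O)cc1OC | starting material
8 | 3-bromo-4-hydroxy-2,6-dimethoxybenzaldehyde | O=Cc1c(OC)c(Br)c(O)cc1OC | intermediate
9 | 3-bromo-2,6-dimethoxy-4-(methoxymethoxy)benzaldehyde | O=Cc1c(OC)c(Br)c(OCOC)cc1OC | intermediate
10 | 2-[3-bromo-2,6-dimethoxy-4-(methoxymethoxy)phenyl]-1,3-dioxolane | COCOc1cc(OC)c(C2OCCO2)c(OC)c1Br | intermediate
11 | isopropyllithium | [Li]C(C)C | starting material
12 | lithium [(Z)-4-methylpent-1-enyl](isopropyl)borate of diol 2 (ate complex) | [Li+].CC(C)C/C=C\[B-]1(C(C)C)O[C@@]2(C)c3cccc4cccc(c34)[C@@]2(C)O1 | intermediate (not isolated)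
13 | mac ester of (3R,4S)-4-[3-(1,3-dioxolan-2-yl)-2,4-dimethoxy-6-(methoxymethoxy)phenyl]-2,6-dimethylheptan-3-ylboronic acid | CC(C)C[C@H](c1c(OCOC)cc(OC)c(C2OCCO2)c1OC)[C@H](B1O[C@@]2(C)c3cccc4cccc(c34)[C@@]2(C)O1)C(C)C | intermediate
14 | mac ester of {(2R,3S)-3-[3-(1,3-dioxolan-2-yl)-2,4-dimethoxy-6-(methoxymethoxy)phenyl]-5-methyl-2-(propan-2-yl)hexyl}boronic acid | CC(C)C[C@H](c1c(OCOC)cc(OC)c(C2OCCO2)c1OC)[C@H](CB1O[C@@]2(C)c3cccc4cccc(c34)[C@@]2(C)O1)C(C)C | intermediate (not isolated)
15 | (2R,3S)-3-[3-(1,3-dioxolan-2-yl)-2,4-dimethoxy-6-(methoxymethoxy)phenyl]-5-methyl-2-(propan-2-yl)hexan-1-ol | CC(C)C[C@H](c1c(OCOC)cc(OC)c(C2OCCO2)c1OC)[C@H](CO)C(C)C | intermediate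
16 | (2R,3S)-3-[3-(1,3-dioxolan-2-yl)-2,4-dimethoxy-6-(methoxymethoxy)phenyl]-5-methyl-2-(propan-2-yl)hexanal | CC(C)C[C@H](c1c(OCOC)cc(OC)c(C2OCCO2)c1OC)[C@H](C=O)C(C)C | intermediate
17 | 1,3,5-tris(benzyloxy)benzene | c1ccc(COc2cc(OCc3ccccc3)cc(OCc3ccccc3)c2)cc1 | starting material
18 | 2-bromo-1,3,5-tris(benzyloxy)benzene | Brc1c(OCc2ccccc2)cc(OCc2ccccc2)cc1OCc1ccccc1 | intermediate
19 | 2,4,6-tris(benzyloxy)phenyllithium | [Li]c1c(OCc2ccccc2)cc(OCc2ccccc2)cc1OCc1ccccc1 | intermediate (not isolated)
20 | (2R,3S)-3-[3-(1,3-dioxolan-2-yl)-2,4-dimethoxy-6-(methoxymethoxy)phenyl]-5-methyl-2-(propan-2-yl)-1-[2,4,6-tris(benzyloxy)phenyl]hexan-1-ol, C1 epimers | CC(C)C[C@H](c1c(OCOC)cc(OC)c(C2OCCO2)c1OC)[C@H](C(O)c1c(OCc2ccccc2)cc(OCc2ccccc2)cc1OCc1ccccc1)C(C)C | intermediate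
21 | (2R,3R,4S)-5,7-dimethoxy-4-(2-methylpropyl)-3-(propan-2-yl)-2-[2,4,6-tris(benzyloxy)phenyl]chromane-6-carbaldehyde | CC(C)C[C@@H]1c2c(cc(OC)c(C=O)c2OC)O[C@@H](c2c(OCc3ccccc3)cc(OCc3ccccc3)cc2OCc2ccccc2)[C@@H]1C(C)C | intermediate
22 | (2R,3R,4S)-5,7-dimethoxy-4-(2-methylpropyl)-3-(propan-2-yl)-2-(2,4,6-trihydroxyphenyl)chromane-6-carbaldehyde | CC(C)C[C@@H]1c2c(cc(OC)c(C=O)c2OC)O[C@@H](c2c(O)cc(O)cc2O)[C@@H]1C(C)C | intermediate
23 | 5-[(2R,3R,4S)-6-formyl-5,7-dimethoxy-4-(2-methylpropyl)-3-(propan-2-yl)chroman-2-yl]-2,4,6-trihydroxybenzene-1,3-dicarbaldehyde | CC(C)C[C@@H]1c2c(cc(OC)c(C=O)c2OC)O[C@@H](c2c(O)c(C=O)c(O)c(C=O)c2O)[C@@H]1C(C)C | intermediate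
24 | 5-[(2R,3R,4S)-6-formyl-5,7-dihydroxy-4-(2-methylpropyl)-3-(propan-2-yl)chroman-2-yl]-2,4,6-trihydroxybenzene-1,3-dicarbaldehyde | CC(C)C[C@@H]1c2c(cc(O)c(C=O)c2O)O[C@@H](c2c(O)c(C=O)c(O)c(C=O)c2O)[C@@H]1C(C)C | target

**Step count**

Total: 14 steps. Longest linear sequence: 11 steps (steps 3–8 and 10–14, from 7).

**Steps most likely to fail**

1. Step 6 (proposed new method). The hindered cationic arylpalladium species may not bind the 1,2-disubstituted alkene of the ate complex, so that direct transfer of a boron ligand to palladium or protodeboronation takes over, or the facial selectivity may be poor. The fallback is reagent-controlled lithiation–borylation, which is known chemistry; it sets out from 10 and comes back to the route at 15. Bromine–lithium exchange on 10 (n-BuLi, THF, −78 °C) and trapping with 2-isopropoxy-4,4,5,5-tetramethyl-1,3,2-dioxaborolane would give the aryl pinacol boronate F1. 3-Methylbutyl N,N-diisopropylcarbamate F2 (from 3-methylbutan-1-ol and N,N-diisopropylcarbamoyl chloride) is deprotonated with s-BuLi/sparteine in Et2O at −78 °C, the antipode being chosen to give R at the benzylic carbon. F1 is added, and warming (MgBr2·OEt2 if needed) should trigger 1,2-migration of the aryl group with loss of the carbamate to give the benzylic boronic ester F3. A second homologation with lithiated 2-methylpropyl N,N-diisopropylcarbamate F4 (s-BuLi/sparteine, antipode chosen to give R at the new carbon) inserts the isopropyl-bearing carbon C3 with retention in the migrating benzylic group and gives the pinacol ester F5, the pinacol analogue of 13. F5 is taken through the conditions of step 7 to 15.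

2. Step 7. The thermally fragile carbenoid may decompose before the congested boron atom captures it, or the ate complex may revert instead of rearranging, so that 13 is returned or merely oxidised. The fallback sets out from 13 and comes back at 16. Zweifel olefination with vinyllithium (from bromoethene and t-BuLi; a stable nucleophile that can be used in excess and warmed), then I2/MeOH and NaOMe, should give the terminal alkene F6 with retention at C3. Lemieux–Johnson cleavage (OsO4 cat., NaIO4, 2,6-lutidine, dioxane/H2O) would then give 16 directly.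

3. Step 11. The benzylic cation may lose the C3 proton and be re-protonated, which would scramble C3, or the MOM-protected oxygen may capture the cation too slowly, so that intermolecular arylation competes. The fallback sets out from 16 and comes back at 23, and thereby also replaces steps 10, 12 and 13. Aqueous acid (HCl, THF/H2O) on 16 removes the MOM group and the dioxolane and should give the lactol F7. Condensation of F7, through its open hydroxy-aldehyde form, with 2,4-diformylphloroglucinol F8 (one step from phloroglucinol by Vilsmeier–Haack formylation; NaOAc, AcOH, rt → 50 °C, no amine) should give an ortho-quinone methide at C2. The free ring A phenol captures it by intramolecular oxa-Michael addition (6-membered closure of O1–C2) to give 23, the aryl group again settling trans to the C3 isopropyl group. The ring A aldehyde, flanked by two methoxy groups, is the less electrophilic carbonyl and should stay out of the condensation.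

**Further compounds**

F1 | step 6 | 2-[3-(1,3-dioxolan-2-yl)-2,4-dimethoxy-6-(methoxymethoxy)phenyl]-4,4,5,5-tetramethyl-1,3,2-dioxaborolane | COCOc1cc(OC)c(C2OCCO2)c(OC)c1B1OC(C)(C)C(C)(C)O1
F2 | step 6 | 3-methylbutyl N,N-diisopropylcarbamate | CC(C)CCOC(=O)N(C(C)C)C(C)C
F3 | step 6 | pinacol ester of (1R)-1-[3-(1,3-dioxolan-2-yl)-2,4-dimethoxy-6-(methoxymethoxy)phenyl]-3-methylbutylboronic acid | CC(C)C[C@H](c1c(OCOC)cc(OC)c(C2OCCO2)c1OC)B1OC(C)(C)C(C)(C)O1
F4 | step 6 | 2-methylpropyl N,N-diisopropylcarbamate | CC(C)COC(=O)N(C(C)C)C(C)C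
F5 | step 6 | pinacol ester of (3R,4S)-4-[3-(1,3-dioxolan-2-yl)-2,4-dimethoxy-6-(methoxymethoxy)phenyl]-2,6-dimethylheptan-3-ylboronic acid | CC(C)C[C@H](c1c(OCOC)cc(OC)c(C2OCCO2)c1OC)[C@H](B1OC(C)(C)C(C)(C)O1)C(C)C
F6 | step 7 | 2-{2,6-dimethoxy-4-(methoxymethoxy)-3-[(3S,4S)-6-methyl-3-(propan-2-yl)hept-1-en-4-yl]phenyl}-1,3-dioxolane | CC(C)C[C@H](c1c(OCOC)cc(OC)c(C2OCCO2)c1OC)[C@H](C=C)C(C)C
F7 | step 11 | (3R,4S)-2-hydroxy-5,7-dimethoxy-4-(2-methylpropyl)-3-(propan-2-yl)chromane-6-carbaldehyde (anomer mixture) | CC(C)C[C@@H]1c2c(cc(OC)c(C=O)c2OC)OC(O)[C@@H]1C(C)C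
F8 | step 11 | 2,4,6-trihydroxybenzene-1,3-dicarbaldehyde (2,4-diformylphloroglucinol) | O=Cc1c(O)cc(O)c(C=O)c1O
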